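**Plan**

- Retrosynthesis: the C1–O acyl bond is cut to free p-coumaric acid, and the two formyl groups are taken back to a C11/C12 dimethyl diester. The 5α-hydroxy/Δ7/9α-H array is traced back, through a 5α,6α-epoxide, to a drima-5,7-diene.
- Ring B of that diene (C5=C6–C7=C8, sp3 C9 and C10) is a cyclohexa-1,3-diene, i.e. the 6π-closure product of the hexatriene C10=C5–C6=C7–C8=C9. The triene is cut at C6=C7 by carbonyl olefination into a C1-oxygenated β-cyclocitral and a 2-(phosphonomethyl)butenedioate.
- What makes this possible: C5 and C10 are the two carbons of a tetrasubstituted 2,6,6-trimethylcyclohexene (ring A) that carries C6 as a formyl carbon, and C8 carries an ester at the 2-position of the triene, which accelerates the ring closure.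
- Forward: ring A from β-cyclocitral; olefination/6π-electrocyclisation then closes ring B (C6–C7 and C9–C10) in one pot; epoxidation/1,4-elimination, hydrogenation, deconjugative protonation, reduction, esterification and oxidation finish the route.
- Stereochemistry: C1 from CBS reduction; C10 from ring closure anti to the C1 pivalate; C5 from α-face epoxidation; C9 from kinetic α-face protonation opposite the C10 methyl.

Key step: step 9

Remark: bicyclic compounds carry drimane numbering (ring A = C1–C5, C10; ring B = C5–C10; C11 on C9, C12 on C8); β is the face of the C10 methyl.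

**Route**

Step 1
Reactants: 1 β-cyclocitral
Product: 3 β-cyclogeranyl acetate, via β-cyclogeraniol 2 (not isolated)
Conditions: NaBH4, MeOH, 0 °C; aqueous work-up; then Ac2O, pyridine, DMAP (cat.), CH2Cl2, rt
Reagents that add atoms: acetic anhydride, CC(=O)OC(C)=O
Why: Hydride 1,2-reduction of the hindered enal followed by DMAP-catalysed O-acetylation (standard carbonyl reduction and acylation); no stereocentre is formed.

Step 2
Reactants: 3 β-cyclogeranyl acetate
Product: 4 (2,6,6-trimethyl-3-oxocyclohex-1-en-1-yl)methyl acetate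
Conditions: Rh2(cap)4 [dirhodium tetrakis(caprolactamate), Rh2(C6H10NO)4] (1 mol %), t-BuOOH (70% aq, 5 equiv), K2CO3 (0.5 equiv), CH2Cl2, rt
Reagents that add atoms: tert-butyl hydroperoxide, CC(C)(C)OO
Why: Radical allylic C–H oxidation (dirhodium caprolactamate/t-BuOOH type): the peroxyl radical abstracts hydrogen from the ring methylene next to the methyl-bearing alkene carbon, the only secondary allylic C–H not deactivated by the acetoxy group, and the mixed peroxide collapses to the conjugated enone, as in the oxidation of β-ionone to its 4-oxo derivative; no stereocentre.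

Step 3
Reactants: 4 (2,6,6-trimethyl-3-oxocyclohex-1-en-1-yl)methyl acetate
Product: 5 [(3R)-3-hydroxy-2,6,6-trimethylcyclohex-1-en-1-yl]methyl acetate
Conditions: (S)-2-methyl-CBS-oxazaborolidine (15 mol %), BH3·SMe2 (0.7 equiv), THF, −20 °C; MeOH quench
Reagents that add atoms: none
Why: Corey–Bakshi–Shibata reduction: the ketone binds the oxazaborolidine with the trisubstituted alkenyl carbon as the large group and the ring CH2 as the small group, so the (S)-catalyst delivers hydride to give the (R)-allylic alcohol (the future C1) by clean 1,2-reduction.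

Step 4
Reactants: 5 [(3R)-3-hydroxy-2,6,6-trimethylcyclohex-1-en-1-yl]methyl acetate
Product: 6 (1R)-3-(acetoxymethyl)-2,4,4-trimethylcyclohex-2-en-1-yl pivalate
Conditions: t-BuCOCl, pyridine, DMAP (cat.), CH2Cl2, 0 °C → rt
Reagents that add atoms: pivaloyl chloride, CC(C)(C)C(=O)Cl
Why: DMAP-catalysed acylation of the secondary allylic alcohol with retention at C1; the pivalate survives methanolysis, phosphonate anions, peracid and amide base and is removed later by LiAlH4.

Step 5
Reactants: 6 (1R)-3-(acetoxymethyl)-2,4,4-trimethylcyclohex-2-en-1-yl pivalate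
Product: 7 (1R)-3-(hydroxymethyl)-2,4,4-trimethylcyclohex-2-en-1-yl pivalate
Conditions: K2CO3 (0.2 equiv), MeOH, 0 °C → rt
Reagents that add atoms: none
Why: Base-catalysed transesterification (Zemplén-type methanolysis) removes the unhindered primary acetate much faster than the tert-butyl-shielded secondary pivalate.

Step 6
Reactants: 7 (1R)-3-(hydroxymethyl)-2,4,4-trimethylcyclohex-2-en-1-yl pivalate
Product: 8 (1R)-3-formyl-2,4,4-trimethylcyclohex-2-en-1-yl pivalate
Conditions: Dess–Martin periodinane, NaHCO3, CH2Cl2, 0 °C → rt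
Reagents that add atoms: none
Why: Dess–Martin oxidation of the primary allylic alcohol to the enal; the pivalate and the C1 stereocentre are untouched.

Step 7
Reactants: 9 dimethyl mesaconate
Product: 10 dimethyl 2-(bromomethyl)fumarate
Conditions: NBS, AIBN (cat.), PhCF3, reflux
Reagents that add atoms: N-bromosuccinimide, O=C1CCC(=O)N1Br
Why: Wohl–Ziegler bromination of the allylic methyl group through the enoate-stabilised radical, a standard preparation of this bromide.

Step 8
Reactants: 10 dimethyl 2-(bromomethyl)fumarate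
Product: 11 dimethyl 2-[(diethoxyphosphoryl)methyl]fumarate
Conditions: P(OEt)3, PhMe, 110 °C
Reagents that add atoms: triethyl phosphite, CCOP(OCC)OCC
Why: Michaelis–Arbuzov reaction at the primary allylic bromide gives the conjugated, 4-phosphonocrotonate-type Horner–Wadsworth–Emmons reagent.

Step 9
Reactants: 8 (1R)-3-formyl-2,4,4-trimethylcyclohex-2-en-1-yl pivalate, 11 dimethyl 2-[(diethoxyphosphoryl)methyl]fumarate
Product: 14 dimethyl 1β-(pivaloyloxy)drima-5,7-diene-11,12-dioate, via the (6E)-triene 12 (not isolated), via the (6Z)-triene 13 (not isolated)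
Conditions: 11 (1.3 equiv), LiN(SiMe3)2 (1.25 equiv), THF, −78 → 0 °C; 8, 0 °C → rt; then PhMe, I2 (5 mol %), 80 °C
Reagents that add atoms: none
Why: Horner–Wadsworth–Emmons olefination of the formyl carbon C6 with lithiated 11 creates C6=C7 and with it the hexatriene C10=C5–C6=C7–C8=C9, whose C10=C5 bond is the tetrasubstituted ring A alkene and whose 2-position (C8) bears an ester; iodine-atom catalysis equilibrates the first-formed (6E)-triene 12 with the (6Z)-isomer 13, the only one that can fold into the helical geometry. Triene 13 then undergoes thermal disrotatory 6π-electrocyclisation, which forms C9–C10 and closes ring B as a cyclohexa-1,3-diene (6π mode, both termini C9 and C10 becoming ring atoms), so that C6–C7 ends as the single bond between C5=C6 and C7=C8. The closest known reaction types are tandem olefination/6π-electrocyclisation of 2-acceptor-substituted trienes and the closure of cis-dienyl-2,6,6-trimethylcyclohexenes (cyclocitral and ionone series) at the methyl-bearing ring carbon. C10: the C1 pivalate sits pseudo-axial to avoid allylic 1,2-strain with the C10 methyl and the C9 terminus should bond to the opposite (α) face, giving the 10β-methyl; a minor face isomer would be a separable diastereomer because C1 is already enantiopure. C9: disrotation from the ester-inside (fumarate-type) triene places the C9 ester cis to the C10 methyl, but this centre is erased on purpose in step 10 and reset in step 12, so any C8=C9 isomerisation (giving the C9 epimer) is harmless. The step needs periselectivity over the reversible 1,7-hydrogen shift from the C10 methyl, which the rate-enhancing ester at C8 and the irreversibility of ring closure should secure.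

Step 10
Reactants: 14 dimethyl 1β-(pivaloyloxy)drima-5,7-diene-11,12-dioate
Product: 16 dimethyl 5α-hydroxy-1β-(pivaloyloxy)drima-6,8-diene-11,12-dioate, via the 5α,6α-epoxide 15 (not isolated)
Conditions: mCPBA (1.1 equiv), NaHCO3, CH2Cl2, 0 °C; wash, dry; then DBU (1.5 equiv), CH2Cl2, rt
Reagents that add atoms: 3-chloroperbenzoic acid, O=C(OO)c1cccc(Cl)c1
Why: Prilezhaev epoxidation followed by base-induced 1,4-elimination (vinylogous E1cB epoxide opening): the peracid attacks the electron-richer γ,δ-bond C5=C6 from the α-face, opposite the C10 methyl and the 4β-methyl as in 5,7-diene steroids, which sets C5, and DBU then removes the acidic C9–H so that the ester dienolate expels the C6–O bond, leaving the 5α tertiary alcohol and a 6,8-diene in which the C9 centre is erased.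

Step 11
Reactants: 16 dimethyl 5α-hydroxy-1β-(pivaloyloxy)drima-6,8-diene-11,12-dioate
Product: 17 dimethyl 5α-hydroxy-1β-(pivaloyloxy)drim-8-ene-11,12-dioate
Conditions: H2 (1 atm), RhCl(PPh3)3 (5 mol %), PhH/EtOH, rt
Reagents that add atoms: none
Why: Homogeneous hydrogenation with Wilkinson's catalyst reduces only the cis-disubstituted C6=C7 bond, the tetrasubstituted diester-bearing C8=C9 bond being inert; no stereocentre is formed.

Step 12
Reactants: 17 dimethyl 5α-hydroxy-1β-(pivaloyloxy)drim-8-ene-11,12-dioate
Product: 19 dimethyl 5α-hydroxy-1β-(pivaloyloxy)drim-7-ene-11,12-dioate (9α-H), via the dilithium dienolate 18 (not isolated)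
Conditions: LiN(i-Pr)2 (2.3 equiv), THF, −78 °C; then AcOH (5 equiv), −78 °C
Reagents that add atoms: none
Why: Deconjugative kinetic protonation: after the hydroxyl, the base removes a γ-hydrogen at C7 (the only acidic C–H) to give the C11 ester dienolate, which is protonated at its α-carbon C9 from the α-face, opposite the axial C10 methyl and possibly relayed by the lithium 5α-alkoxide, giving the Δ7 ester with the equatorial 9β-ester, whereas γ-protonation would merely return 17.

Step 13
Reactants: 19 dimethyl 5α-hydroxy-1β-(pivaloyloxy)drim-7-ene-11,12-dioate (9α-H)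
Product: 20 drim-7-ene-1β,5α,11,12-tetraol
Conditions: LiAlH4 (6 equiv), THF, 0 °C → rt; Fieser work-up
Reagents that add atoms: none
Why: LiAlH4 reduction takes both methyl esters to primary alcohols (1,2-reduction of the enoate) and cleaves the pivalate in the same operation, after which C9 can no longer epimerise.

Step 14
Reactants: 20 drim-7-ene-1β,5α,11,12-tetraol
Product: 21 11,12-bis(triethylsilyloxy)drim-7-ene-1β,5α-diol
Conditions: Et3SiCl (2.2 equiv), imidazole, CH2Cl2, −20 °C
Reagents that add atoms: chlorotriethylsilane, CC[Si](Cl)(CC)CC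
Why: Silylation discriminates the two primary hydroxyls from the hindered secondary C1–OH (next to quaternary C10) and the tertiary C5–OH.

Step 15
Reactants: 22 p-coumaric acid
Product: 24 (E)-3-[4-(tert-butyldimethylsilyloxy)phenyl]prop-2-enoic acid, via the bis-silylated acid 23 (not isolated)
Conditions: TBSCl (2.3 equiv), imidazole, DMF, rt; then K2CO3, THF/MeOH/H2O, rt; mild acid work-up
Reagents that add atoms: tert-butyldimethylsilyl chloride, CC(C)(C)[Si](C)(C)Cl
Why: Exhaustive silylation followed by selective hydrolysis of the labile silyl ester leaves the aryl silyl ether (standard phenol protection); the E-alkene is unchanged.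

Step 16
Reactants: 21 11,12-bis(triethylsilyloxy)drim-7-ene-1β,5α-diol, 24 (E)-3-[4-(tert-butyldimethylsilyloxy)phenyl]prop-2-enoic acid
Product: 26 11,12-bis(triethylsilyloxy)-5α-hydroxydrim-7-en-1β-yl (E)-3-[4-(tert-butyldimethylsilyloxy)phenyl]prop-2-enoate, via the mixed anhydride 25 (not isolated)
Conditions: 24, 2,4,6-trichlorobenzoyl chloride, Et3N, THF, rt; then 21, DMAP, PhMe, rt → 50 °C
Reagents that add atoms: none
Why: Yamaguchi esterification: the mixed anhydride with DMAP acylates the hindered equatorial C1–OH while the tertiary C5–OH stays free, and C1 keeps its configuration because only the acyl–oxygen bond is formed.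

Step 17
Reactants: 26 11,12-bis(triethylsilyloxy)-5α-hydroxydrim-7-en-1β-yl (E)-3-[4-(tert-butyldimethylsilyloxy)phenyl]prop-2-enoate
Product: 27 5α-hydroxy-11,12-dioxodrim-7-en-1β-yl (E)-3-[4-(tert-butyldimethylsilyloxy)phenyl]prop-2-enoate
Conditions: (COCl)2 (5 equiv), DMSO (10 equiv), CH2Cl2, −78 → −40 °C; then Et3N (12 equiv), −78 → 0 °C
Reagents that add atoms: none
Why: Swern oxidation applied directly to primary triethylsilyl ethers: the chlorosulfonium salt exchanges each primary Et3Si–O for an alkoxysulfonium ion and Et3N then gives both aldehydes at once, so no hydroxy-aldehyde (lactol or lactone) stage arises, while the aryl silyl ether and the tertiary alcohol persist and the cold amine treatment, as used for polygodial, should leave C9 intact.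

Step 18
Reactants: 27 5α-hydroxy-11,12-dioxodrim-7-en-1β-yl (E)-3-[4-(tert-butyldimethylsilyloxy)phenyl]prop-2-enoate
Product: 28 1β-[(E)-p-coumaroyloxy]-5α-hydroxydrim-7-ene-11,12-dial (1R,5R,9R,10S)
Conditions: HF·pyridine, pyridine/THF, 0 °C
Reagents that add atoms: none
Why: Fluoride cleavage of the aryl silyl ether under buffered, non-basic conditions frees the phenol without epimerising C9 or dehydrating the 5-hydroxyl.

**Compound list**

1 | β-cyclocitral (2,6,6-trimethylcyclohex-1-ene-1-carbaldehyde) | CC1=C(C=O)C(C)(C)CCC1 | starting material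
2 | β-cyclogeraniol | CC1=C(CO)C(C)(C)CCC1 | intermediate
3 | β-cyclogeranyl acetate | CC(=O)OCC1=C(C)CCCC1(C)C | intermediate
4 | (2,6,6-trimethyl-3-oxocyclohex-1-en-1-yl)methyl acetate | CC(=O)OCC1=C(C)C(=O)CCC1(C)C | intermediate
5 | [(3R)-3-hydroxy-2,6,6-trimethylcyclohex-1-en-1-yl]methyl acetate | CC1(C)CC[C@@H](O)C(C)=C1COC(C)=O | intermediate
6 | (1R)-3-(acetoxymethyl)-2,4,4-trimethylcyclohex-2-en-1-yl pivalate | CC1(C)CC[C@@H](OC(=O)C(C)(C)C)C(C)=C1COC(C)=O | intermediate
7 | (1R)-3-(hydroxymethyl)-2,4,4-trimethylcyclohex-2-en-1-yl pivalate | CC1(C)CC[C@@H](OC(=O)C(C)(C)C)C(C)=C1CO | intermediate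
8 | (1R)-3-formyl-2,4,4-trimethylcyclohex-2-en-1-yl pivalate | CC1(C)CC[C@@H](OC(=O)C(C)(C)C)C(C)=C1C=O | intermediate
9 | dimethyl mesaconate (dimethyl (2E)-2-methylbut-2-enedioate) | COC(=O)/C=C(\C)C(=O)OC | starting material
10 | dimethyl 2-(bromomethyl)fumarate (ester groups trans) | COC(=O)/C=C(\CBr)C(=O)OC | intermediate
11 | dimethyl 2-[(diethoxyphosphoryl)methyl]fumarate (ester groups trans) | CCOP(=O)(OCC)C/C(C(=O)OC)=C\C(=O)OC | intermediate
12 | (6E)-triene: dimethyl 2-{(E)-2-[(3R)-2,6,6-trimethyl-3-(pivaloyloxy)cyclohex-1-en-1-yl]ethenyl}fumarate | CC1(C)CC[C@@H](OC(=O)C(C)(C)C)C(C)=C1/C=C/C(C(=O)OC)=C\C(=O)OC | intermediate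
13 | (6Z)-triene: dimethyl 2-{(Z)-2-[(3R)-2,6,6-trimethyl-3-(pivaloyloxy)cyclohex-1-en-1-yl]ethenyl}fumarate | CC1(C)CC[C@@H](OC(=O)C(C)(C)C)C(C)=C1/C=C\C(C(=O)OC)=C/C(=O)OC | intermediate
14 | dimethyl 1β-(pivaloyloxy)drima-5,7-diene-11,12-dioate (10β-methyl; C9 ester drawn β, its C9 epimer equally usable) | CC1(C)CC[C@@H](OC(=O)C(C)(C)C)[C@]2(C)[C@@H](C(=O)OC)C(C(=O)OC)=CC=C12 | intermediate
15 | dimethyl 5α,6α-epoxy-1β-(pivaloyloxy)drim-7-ene-11,12-dioate | CC1(C)CC[C@@H](OC(=O)C(C)(C)C)[C@]2(C)[C@@H](C(=O)OC)C(C(=O)OC)=C[C@@H]3O[C@]123 | intermediate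
16 | dimethyl 5α-hydroxy-1β-(pivaloyloxy)drima-6,8-diene-11,12-dioate | CC1(C)CC[C@@H](OC(=O)C(C)(C)C)[C@]2(C)C(C(=O)OC)=C(C(=O)OC)C=C[C@@]12O | intermediate
17 | dimethyl 5α-hydroxy-1β-(pivaloyloxy)drim-8-ene-11,12-dioate | CC1(C)CC[C@@H](OC(=O)C(C)(C)C)[C@]2(C)C(C(=O)OC)=C(C(=O)OC)CC[C@@]12O | intermediate
18 | dilithium 5-alkoxide/C11 ester dienolate of 17 | CC1(C)CC[C@@H](OC(=O)C(C)(C)C)[C@]2(C)C(=C([O-])OC)C(C(=O)OC)=CC[C@@]12[O-].[Li+].[Li+] | intermediate
19 | dimethyl 5α-hydroxy-1β-(pivaloyloxy)drim-7-ene-11,12-dioate (9α-H, 9β-ester) | CC1(C)CC[C@@H](OC(=O)C(C)(C)C)[C@]2(C)[C@@H](C(=O)OC)C(C(=O)OC)=CC[C@@]12O | intermediate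
20 | drim-7-ene-1β,5α,11,12-tetraol | CC1(C)CC[C@@H](O)[C@]2(C)[C@@H](CO)C(CO)=CC[C@@]12O | intermediate
21 | 11,12-bis(triethylsilyloxy)drim-7-ene-1β,5α-diol | CC1(C)CC[C@@H](O)[C@]2(C)[C@@H](CO[Si](CC)(CC)CC)C(CO[Si](CC)(CC)CC)=CC[C@@]12O | intermediate
22 | p-coumaric acid | O=C(O)/C=C/c1ccc(O)cc1 | starting material
23 | tert-butyldimethylsilyl (E)-3-[4-(tert-butyldimethylsilyloxy)phenyl]prop-2-enoate | CC(C)(C)[Si](C)(C)OC(=O)/C=C/c1ccc(O[Si](C)(C)C(C)(C)C)cc1 | intermediate
24 | (E)-3-[4-(tert-butyldimethylsilyloxy)phenyl]prop-2-enoic acid | O=C(O)/C=C/c1ccc(O[Si](C)(C)C(C)(C)C)cc1 | intermediate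
25 | mixed anhydride of 24 with 2,4,6-trichlorobenzoic acid | O=C(/C=C/c1ccc(O[Si](C)(C)C(C)(C)C)cc1)OC(=O)c1c(Cl)cc(Cl)cc1Cl | intermediate
26 | 11,12-bis(triethylsilyloxy)-5α-hydroxydrim-7-en-1β-yl (E)-3-[4-(tert-butyldimethylsilyloxy)phenyl]prop-2-enoate | CC1(C)CC[C@@H](OC(=O)/C=C/c2ccc(O[Si](C)(C)C(C)(C)C)cc2)[C@]2(C)[C@@H](CO[Si](CC)(CC)CC)C(CO[Si](CC)(CC)CC)=CC[C@@]12O | intermediate
27 | 5α-hydroxy-11,12-dioxodrim-7-en-1β-yl (E)-3-[4-(tert-butyldimethylsilyloxy)phenyl]prop-2-enoate | CC1(C)CC[C@@H](OC(=O)/C=C/c2ccc(O[Si](C)(C)C(C)(C)C)cc2)[C@]2(C)[C@@H](C=O)C(C=O)=CC[C@@]12O | intermediate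
28 | 1β-[(E)-p-coumaroyloxy]-5α-hydroxydrim-7-ene-11,12-dial, (1R,5R,9R,10S) | CC1(C)CC[C@@H](OC(=O)/C=C/c2ccc(O)cc2)[C@]2(C)[C@@H](C=O)C(C=O)=CC[C@@]12O | target

**Step count**

Total: 18 steps. Longest linear sequence: 15 steps (steps 1–6, 9–14 and 16–18).

**Steps most likely to fail, with fallbacks**

Step 9. The olefination of the hindered enal may stall, the triene may be drained by sigmatropic hydrogen shifts before it closes, or the closure may discriminate poorly between the two faces of C10. The fallback builds the same ring by a cycloaddition and sets out from 8. Wittig methylenation (Ph3P=CH2, THF) should give (1R)-3-ethenyl-2,4,4-trimethylcyclohex-2-en-1-yl pivalate F1. Diels–Alder reaction with dimethyl acetylenedicarboxylate (PhMe, 110 °C), again anti to the pivalate, should give dimethyl 1β-(pivaloyloxy)drima-5,8-diene-11,12-dioate F2. mCPBA should epoxidise the isolated, electron-richer C5=C6 bond from the α-face to give dimethyl 5α,6α-epoxy-1β-(pivaloyloxy)drim-8-ene-11,12-dioate F3. DBU then removes a C7–H (γ to the C11 ester) and opens the epoxide by β-elimination, which returns the route at 16.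

Step 10. The peracid may attack the wrong face or the wrong double bond of the diene, or the elimination may stop at the epoxide. The fallback installs the C5 oxygen by cycloaddition and sets out from 14. Dye-sensitised photo-oxygenation (O2, tetraphenylporphyrin, visible light, CH2Cl2) should add singlet oxygen across C5 and C8 on the α-face to give dimethyl 5α,8α-epidioxy-1β-(pivaloyloxy)drim-6-ene-11,12-dioate F4. DBU removes the C9–H and cleaves the C8–O bond by β-elimination to give dimethyl 5α-hydroperoxy-1β-(pivaloyloxy)drima-6,8-diene-11,12-dioate F5. Triphenylphosphine reduces the hydroperoxide, which returns the route at 16.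

Step 12. Protonation of the dienolate may occur on the β-face or at C7, or the base may attack an ester before it removes the C7 hydrogen. The fallback sets C9 by hydrogen delivery instead of protonation and sets out from 16, bypassing steps 11 and 12. 1,4-Hydrogenation of the cisoid 6,8-diene with (naphthalene)Cr(CO)3 and H2 (THF, 45 °C) should add both hydrogens to the diene termini C6 and C9 from the metal-bound α-face, opposite the C10 methyl, and leave C7=C8. This returns the route at 19; no new compound is involved (F0).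

Further compounds
F1 | step 9 | (1R)-3-ethenyl-2,4,4-trimethylcyclohex-2-en-1-yl pivalate | CC1(C)CC[C@@H](OC(=O)C(C)(C)C)C(C)=C1C=C
F2 | step 9 | dimethyl 1β-(pivaloyloxy)drima-5,8-diene-11,12-dioate | CC1(C)CC[C@@H](OC(=O)C(C)(C)C)[C@]2(C)C(C(=O)OC)=C(C(=O)OC)CC=C12
F3 | step 9 | dimethyl 5α,6α-epoxy-1β-(pivaloyloxy)drim-8-ene-11,12-dioate | CC1(C)CC[C@@H](OC(=O)C(C)(C)C)[C@]2(C)C(C(=O)OC)=C(C(=O)OC)C[C@@H]3O[C@]123
F4 | step 10 | dimethyl 5α,8α-epidioxy-1β-(pivaloyloxy)drim-6-ene-11,12-dioate | CC1(C)CC[C@@H](OC(=O)C(C)(C)C)[C@]2(C)[C@@H](C(=O)OC)[C@@]3(C(=O)OC)C=C[C@@]12OO3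
F5 | step 10 | dimethyl 5α-hydroperoxy-1β-(pivaloyloxy)drima-6,8-diene-11,12-dioate | CC1(C)CC[C@@H](OC(=O)C(C)(C)C)[C@]2(C)C(C(=O)OC)=C(C(=O)OC)C=C[C@@]12OO
F0 | step 12 | none | none
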